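**Plan** (labdane numbering; α is the face carrying C19, C20 and the C9 side chain, β is the face of C18, H5, H9 and the C3 oxygen of the target)
Cuts: C12–C13 (B-alkyl Suzuki), C11=C12 (methylenation), ring B at C9–C10 and C7–C8 (Diels–Alder), C5–C6 (Stille), C10–C20 (enolate methylation), C4–C19 (formaldehyde aldol).
Enabling feature: in ring B the quaternary C10 is bonded to C9, C9 carries chain carbon C11 and C8 carries CH3-17. Ring B is therefore the sum of a ring A diene C10=C5–C6=C7 and the alkyne C8≡C9 of methyl but-2-ynoate, whose ester carbon is C11.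
Forward: ring A comes from 2-methylcyclohexane-1,3-dione and is turned into the vinylcyclohexene. Ring B closes in the cycloaddition, Δ5 is hydrogenated, Δ8 is moved to Δ7, the C13–C16 enoate is joined, and C3 is corrected last.
Stereochemistry: C4 (with a temporary 3α-oxygen) comes from a Ru transfer-hydrogenation desymmetrisation and C10 from diene-face selection by ring A. C5 and C9 come from hydrogen delivery opposite axial C20/C19, C3 from bulky-hydride reduction of the 3-ketone, and 13E from an (E)-enol triflate.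

Key step: step 8

Abbreviations: TBS = tert-butyldimethylsilyl, TBDPS = tert-butyldiphenylsilyl, TMSE = 2-(trimethylsilyl)ethyl.
Assumption: the (R,R)-TsDPEN catalyst is taken to give the 3R carbinol, with the quaternary, carbonyl-bearing side of the ketone playing the part of the aryl group in the usual model; if the sense is opposite, the (S,S) catalyst is used.

Step 1
Reactants: 1 2-methylcyclohexane-1,3-dione; 2 formaldehyde
Product: 3 2-(hydroxymethyl)-2-methylcyclohexane-1,3-dione
Conditions: 37% aq. CH2O, NaHCO3 (cat.), H2O–THF, rt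
Reagents that add atoms: none
Why: Aldol-type hydroxymethylation of the acidic C–H between the two carbonyl groups forms C4–C19 and the still prochiral quaternary C4, and the adduct cannot dehydrate because C4 keeps no hydrogen.

Step 2
Reactants: 3 2-(hydroxymethyl)-2-methylcyclohexane-1,3-dione
Product: 4 2-[(TBDPS-oxy)methyl]-2-methylcyclohexane-1,3-dione
Conditions: t-BuPh2SiCl, imidazole, DMF, 0 °C → rt
Reagents that add atoms: tert-butyl(chloro)diphenylsilane CC(C)(C)[Si](Cl)(c1ccccc1)c1ccccc1
Why: Imidazole-mediated silylation of the primary alcohol blocks retro-aldol loss of formaldehyde and makes C19 the large substituent on C4 that steers step 3.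

Step 3
Reactants: 4 2-[(TBDPS-oxy)methyl]-2-methylcyclohexane-1,3-dione
Product: 5 (2R,3R)-2-[(TBDPS-oxy)methyl]-3-hydroxy-2-methylcyclohexan-1-one (OH cis to CH2OSi)
Conditions: RuCl(p-cymene)[(R,R)-TsDPEN] (1 mol%), HCO2H–Et3N 5:2, CH2Cl2, rt
Reagents that add atoms: none
Why: Noyori-type asymmetric transfer hydrogenation used as a desymmetrisation of a 2,2-disubstituted cyclic 1,3-diketone: the chiral Ru hydride picks one of the two enantiotopic carbonyl groups and attacks it on the ring face that carries the small methyl group, which sets C3 (R) and C4 (R) at once with O3 cis to C19, while the hindered hydroxy ketone is reduced further only slowly.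

Step 4
Reactants: 5 (2R,3R)-hydroxy ketone
Product: 6 (2R,3R)-3-(TBS-oxy)-2-[(TBDPS-oxy)methyl]-2-methylcyclohexan-1-one
Conditions: t-BuMe2SiOTf, 2,6-lutidine, CH2Cl2, −78 → 0 °C
Reagents that add atoms: tert-butyldimethylsilyl trifluoromethanesulfonate CC(C)(C)[Si](C)(C)OS(=O)(=O)C(F)(F)F
Why: Silyl triflate silylation of the hindered secondary alcohol with a non-nucleophilic base avoids retro-aldol ring opening and installs a bulky ether that can later be removed beside the TBDPS ether.

Step 5
Reactants: 6 bis-silyl ketone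
Product: 8 (2R,3R,6RS)-3-(TBS-oxy)-2-[(TBDPS-oxy)methyl]-2,6-dimethylcyclohexan-1-one (epimers at C10), via lithium enolate 7 (not isolated)
Conditions: LiN(i-Pr)2, THF, −78 °C; MeI, −78 → −20 °C
Reagents that add atoms: iodomethane CI; lithium diisopropylamide (its lithium stays only in 7) [Li+].CC(C)[N-]C(C)C
Why: Kinetic enolate alkylation in which C10 is the only enolisable position because C4 is quaternary, so C20 enters regiospecifically, and the C10 configuration is irrelevant since this carbon becomes sp2 in step 6.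

Step 6
Reactants: 8 methyl ketone
Product: 10 (5R,6R)-5-(TBS-oxy)-6-[(TBDPS-oxy)methyl]-2,6-dimethylcyclohex-1-en-1-yl trifluoromethanesulfonate, via potassium enolate 9 (not isolated)
Conditions: KN(SiMe3)2, THF, −78 → 0 °C; PhNTf2, 0 °C → rt
Reagents that add atoms: N-phenylbis(trifluoromethanesulfonimide) O=S(=O)(N(c1ccccc1)S(=O)(=O)C(F)(F)F)C(F)(F)F; potassium hexamethyldisilazide (its potassium stays only in 9) [K+].C[Si](C)(C)[N-][Si](C)(C)C
Why: Enolate O-triflation in which the single remaining α-hydrogen at C10 allows only the tetrasubstituted C5=C10 enolate, trapped as is routine for 2,2,6-trisubstituted cyclohexanones.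

Step 7
Reactants: 10 enol triflate; 11 tributyl(vinyl)stannane
Product: 12 ring A diene tert-butyl{[(1R,6R)-6-(TBS-oxy)-1,3-dimethyl-2-vinylcyclohex-2-en-1-yl]methoxy}diphenylsilane (O3 cis to C19)
Conditions: Pd(PPh3)4 (5 mol%), LiCl, THF, reflux
Reagents that add atoms: none
Why: Stille coupling of a vinyl triflate with the small vinylstannane in the presence of LiCl forms C5–C6 and completes the diene C10=C5–C6=C7 without touching C3 or C4.

Step 8
Reactants: 12 ring A diene; 13 methyl but-2-ynoate
Product: 14 methyl 3α-(TBS-oxy)-19-(TBDPS-oxy)-12,13,14,15,16-pentanorlabda-5,8-dien-11-oate (C20 α cis to C19)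
Conditions: 13 (3 equiv), EtAlCl2 (2.5 equiv), CH2Cl2, −40 → 0 °C; aqueous work-up, chromatography
Reagents that add atoms: none
Why: The EtAlCl2-bound ynoate and the s-cis diene C10=C5–C6=C7 combine in a concerted but strongly asynchronous [4+2] cycloaddition in which the electrophilic β-carbon C8 bonds ahead to the unsubstituted terminus C7 while positive charge builds up at the fully substituted C10, on which C9 then closes, so that the ester carbon becomes C11 next to the quaternary centre and the alkyne methyl becomes C17. The closest known reaction type is the Diels–Alder addition of acetylenic esters to 2,6,6-trisubstituted 1-vinylcyclohexenes, which gives bicyclic 1,4-dienes with an angular methyl group; a but-2-ynoate is much less reactive than an acetylenedicarboxylate, hence Lewis acid activation at low temperature instead of heat. Ring B closes as a six-membered carbocycle (Δ5,Δ8 1,4-cyclohexadiene) by intermolecular cycloaddition, both new σ-bonds (C9–C10 and C7–C8) being made on the same diene face. C10 is the only new stereocentre (an alkyne poses no endo/exo question), and because the flat ring B forces C9 to end equatorial and C20 axial on ring A, each half-chair of 12 can react only on the face opposite to its pseudoaxial C4 substituent. The half-chair with O3 equatorial, the small C18 methyl in the pseudoequatorial site next to H6 and C19 pseudoaxial on the α face offers a β face lined only by hydrogens at C1 and C3, whereas the other half-chair would have to be attacked on the α face past an axial OTBS group standing 1,3 to C1, just where the aluminium-bound ester must lie; addition should therefore take place on the β face and push C20 to the α face, cis to C19. The selectivities needed are thus regiochemistry (secured by the polarity match C8/C7) and diene-face choice (secured by the 3α-OTBS/4α-CH2OTBDPS pair), and open-chain silyl ethers are used on purpose, since a cis-fused cyclic 3,19-acetal would hold ring A in the O3-axial, C18-pseudoaxial half-chair and expose the wrong face.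

Step 9
Reactants: 14 5,8-dienoate
Product: 15 methyl 3α-(TBS-oxy)-19-(TBDPS-oxy)-12,13,14,15,16-pentanorlabd-8-en-11-oate (H5 β trans-decalin)
Conditions: H2 (3 atm), 10% Pd/C, EtOAc, rt
Reagents that add atoms: none
Why: Heterogeneous catalytic hydrogenation saturates the trisubstituted Δ5 while the tetrasubstituted, ester-conjugated Δ8 stays inert, and hydrogen arrives on the β face because the α face is covered by the axial C20 and C19 groups, which sets H5 β.

Step 10
Reactants: 15 conjugated 8-en-11-oate
Product: 17 methyl 3α-(TBS-oxy)-19-(TBDPS-oxy)-12,13,14,15,16-pentanorlabd-7-en-11-oate (H9 β ester equatorial), via potassium dienolate 16 (not isolated)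
Conditions: KN(SiMe3)2 (1.5 equiv), THF–DMPU, −78 → 0 °C; recool to −78 °C, AcOH
Reagents that add atoms: potassium hexamethyldisilazide (its potassium stays only in 16) [K+].C[Si](C)(C)[N-][Si](C)(C)C
Why: Deconjugative protonation of an extended enolate in which reversible γ-deprotonation by a potassium amide in a polar medium funnels the ester into the planar s-trans endocyclic dienolate (loss of H7) instead of the crowded s-cis exocyclic one (loss of a C17 hydrogen), and kinetic α-protonation on the β face opposite axial C20 sets H9 β.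

Step 11
Reactants: 17 7-en-11-oate
Product: 18 3α-(TBS-oxy)-19-(TBDPS-oxy)-12,13,14,15,16-pentanorlabd-7-en-11-ol
Conditions: LiAlH4, Et2O, 0 °C
Reagents that add atoms: none
Why: Standard LiAlH4 reduction of the hindered ester gives the primary alcohol without affecting the silyl ethers, Δ7 or C9.

Step 12
Reactants: 18 11-alcohol
Product: 19 3α-(TBS-oxy)-19-(TBDPS-oxy)-12,13,14,15,16-pentanorlabd-7-en-11-al
Conditions: Dess–Martin periodinane, pyridine, CH2Cl2, 0 °C → rt
Reagents that add atoms: none
Why: Dess–Martin oxidation under buffered, essentially neutral conditions gives the β,γ-unsaturated aldehyde without epimerising C9 or drawing Δ7 into conjugation.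

Step 13
Reactants: 19 11-aldehyde
Product: 20 3α-(TBS-oxy)-19-(TBDPS-oxy)-13,14,15,16-tetranorlabda-7,11-diene
Conditions: Ph3PCH3Br, KN(SiMe3)2, THF, 0 °C; then 19, −78 → 0 °C
Reagents that add atoms: methyltriphenylphosphonium bromide C[P+](c1ccccc1)(c1ccccc1)c1ccccc1.[Br-]
Why: Wittig methylenation with the small, highly reactive non-stabilised ylide adds C12 at low temperature faster than the aldehyde can enolise, so C9 and Δ7 are preserved.

Step 14
Reactants: 21 2,2,6-trimethyl-4H-1,3-dioxin-4-one; 22 2-(trimethylsilyl)ethanol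
Product: 24 TMSE 3-oxobutanoate, via acetylketene 23 (not isolated)
Conditions: toluene, reflux
Reagents that add atoms: none
Why: Thermal retro-[4+2] cleavage of the dioxinone releases acetylketene, which the alcohol traps (acetoacetylation) to give the fluoride-labile ester of the C13–C16 unit.

Step 15
Reactants: 24 TMSE 3-oxobutanoate
Product: 26 TMSE (E)-3-(trifluoromethylsulfonyloxy)but-2-enoate, via tetramethylammonium enolate 25 (not isolated)
Conditions: Tf2O, 25% aq. Me4NOH, hexanes, 0–5 °C
Reagents that add atoms: trifluoromethanesulfonic anhydride O=S(=O)(OS(=O)(=O)C(F)(F)F)C(F)(F)F; tetramethylammonium hydroxide (its cation stays only in 25) C[N+](C)(C)C.[OH-]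
Why: Stereoselective biphasic enol triflation of an acetoacetate in which the non-coordinating ammonium counter-ion favours the open, non-chelated (E)-enolate, so the triflate ends trans to the ester group.

Step 16
Reactants: 20 7,11-diene; 26 (E)-enol triflate
Product: 28 TMSE (13E)-3α-(TBS-oxy)-19-(TBDPS-oxy)labda-7,13-dien-15-oate, via B-alkyl-9-BBN 27 (not isolated)
Conditions: 9-BBN-H, THF, rt; then 26, PdCl2(dppf) (5 mol%), AsPh3, 3 M aq. K3PO4, DMF, rt → 45 °C
Reagents that add atoms: 9-borabicyclo[3.3.1]nonane (its boryl group stays only in 27) [H]B1C2CCCC1CCC2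
Why: Hydroboration followed by B-alkyl Suzuki–Miyaura coupling: 9-BBN-H adds anti-Markovnikov to the monosubstituted C11=C12 alkene only (the trisubstituted Δ7 is inert at rt) and the palladium catalyst joins C12 to C13 with retention of the enol triflate geometry, which fixes 13E.

Step 17
Reactants: 28 fully protected dienoate
Product: 29 TMSE (13E)-19-(TBDPS-oxy)-3α-hydroxylabda-7,13-dien-15-oate
Conditions: camphorsulfonic acid (cat.), MeOH–CH2Cl2 1:1, rt
Reagents that add atoms: none
Why: Acid-catalysed methanolysis distinguishes the two silyl ethers by their very different acid lability, so the TBS ether is cleaved while the TBDPS ether, the TMSE ester and both alkenes remain.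

Step 18
Reactants: 29 3α-alcohol
Product: 30 TMSE (13E)-19-(TBDPS-oxy)-3-oxolabda-7,13-dien-15-oate
Conditions: Dess–Martin periodinane, pyridine, CH2Cl2, rt
Reagents that add atoms: none
Why: Dess–Martin oxidation of the equatorial alcohol gives the 3-ketone, which cannot undergo retro-aldol cleavage or β-elimination because O19 is silylated and C4 is quaternary.

Step 19
Reactants: 30 3-ketone
Product: 31 TMSE (13E)-19-(TBDPS-oxy)-3β-hydroxylabda-7,13-dien-15-oate (OH axial trans to C19)
Conditions: LiBH(s-Bu)3 (L-Selectride), THF, −78 °C; H2O quench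
Reagents that add atoms: none
Why: Bulky trialkylborohydride reduction of a locked cyclohexanone proceeds by equatorial attack, as known for 4,4-disubstituted 3-oxo terpenoids, which gives the axial 3β-alcohol (3S as in the target), and at −78 °C the ketone reacts far faster than the β,β-disubstituted enoate.

Step 20
Reactants: 31 3β-alcohol
Product: 32 TMSE (13E)-3β-acetoxy-19-(TBDPS-oxy)labda-7,13-dien-15-oate
Conditions: Ac2O, DMAP, Et3N, CH2Cl2, rt
Reagents that add atoms: acetic anhydride CC(=O)OC(C)=O
Why: DMAP-catalysed acylation acetylates the only free hydroxyl group, hindered and axial as it is, with retention at C3.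

Step 21
Reactants: 32 protected acetate
Product: 33 (13E)-3β-acetoxy-19-hydroxylabda-7,13-dien-15-oic acid of the ent series (3S,4R,5S,9R,10S) = CNP0129162.1
Conditions: Bu4NF, THF, 0 °C → rt; 0.5 M aq. HCl work-up
Reagents that add atoms: none
Why: Fluoride-induced desilylation cleaves the TBDPS ether and fragments the TMSE ester to the acid, ethylene and Me3SiF in one operation, and the acetate stays in place because O3 (axial, β) and C19 (axial, α) are antiperiplanar, so acyl migration has no cyclic pathway.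

**Compound list**
1 | 2-methylcyclohexane-1,3-dione | CC1C(=O)CCCC1=O | starting material
2 | formaldehyde | C=O | starting material
3 | 2-(hydroxymethyl)-2-methylcyclohexane-1,3-dione | CC1(CO)C(=O)CCCC1=O | intermediate
4 | 2-[(TBDPS-oxy)methyl]-2-methylcyclohexane-1,3-dione | CC1(CO[Si](c2ccccc2)(c2ccccc2)C(C)(C)C)C(=O)CCCC1=O | intermediate
5 | (2R,3R)-2-[(TBDPS-oxy)methyl]-3-hydroxy-2-methylcyclohexan-1-one | O[C@@H]1CCCC(=O)[C@]1(C)CO[Si](c2ccccc2)(c2ccccc2)C(C)(C)C | intermediate
6 | (2R,3R)-3-(TBS-oxy)-2-[(TBDPS-oxy)methyl]-2-methylcyclohexan-1-one | CC(C)(C)[Si](C)(C)O[C@@H]1CCCC(=O)[C@]1(C)CO[Si](c2ccccc2)(c2ccccc2)C(C)(C)C | intermediate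
7 | lithium enolate of 6 (C5=C10) | [Li+].CC(C)(C)[Si](C)(C)O[C@@H]1CCC=C([O-])[C@]1(C)CO[Si](c2ccccc2)(c2ccccc2)C(C)(C)C | intermediate
8 | (2R,3R,6RS)-3-(TBS-oxy)-2-[(TBDPS-oxy)methyl]-2,6-dimethylcyclohexan-1-one | CC(C)(C)[Si](C)(C)O[C@@H]1CCC(C)C(=O)[C@]1(C)CO[Si](c2ccccc2)(c2ccccc2)C(C)(C)C | intermediate
9 | potassium enolate of 8 (tetrasubstituted C5=C10) | [K+].CC(C)(C)[Si](C)(C)O[C@@H]1CCC(C)=C([O-])[C@]1(C)CO[Si](c2ccccc2)(c2ccccc2)C(C)(C)C | intermediate
10 | (5R,6R)-5-(TBS-oxy)-6-[(TBDPS-oxy)methyl]-2,6-dimethylcyclohex-1-en-1-yl triflate | CC(C)(C)[Si](C)(C)O[C@@H]1CCC(C)=C(OS(=O)(=O)C(F)(F)F)[C@]1(C)CO[Si](c2ccccc2)(c2ccccc2)C(C)(C)C | intermediate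
11 | tributyl(vinyl)stannane | C=C[Sn](CCCC)(CCCC)CCCC | starting material
12 | ring A diene, (1R,6R), O3 cis to C19 | CC(C)(C)[Si](C)(C)O[C@@H]1CCC(C)=C(C=C)[C@]1(C)CO[Si](c2ccccc2)(c2ccccc2)C(C)(C)C | intermediate
13 | methyl but-2-ynoate | CC#CC(=O)OC | starting material
14 | methyl 3α-(TBS-oxy)-19-(TBDPS-oxy)-12,13,14,15,16-pentanorlabda-5,8-dien-11-oate, C20 α | CC(C)(C)[Si](C)(C)O[C@@H]1CC[C@]2(C)C(=CCC(C)=C2C(=O)OC)[C@]1(C)CO[Si](c3ccccc3)(c3ccccc3)C(C)(C)C | intermediate
15 | methyl 3α-(TBS-oxy)-19-(TBDPS-oxy)-12,13,14,15,16-pentanorlabd-8-en-11-oate, H5 β | CC(C)(C)[Si](C)(C)O[C@@H]1CC[C@]2(C)[C@H](CCC(C)=C2C(=O)OC)[C@]1(C)CO[Si](c3ccccc3)(c3ccccc3)C(C)(C)C | intermediate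
16 | potassium 7,9(11)-dienolate of 15 | [K+].CC(C)(C)[Si](C)(C)O[C@@H]1CC[C@]2(C)[C@H](CC=C(C)C2=C([O-])OC)[C@]1(C)CO[Si](c3ccccc3)(c3ccccc3)C(C)(C)C | intermediate
17 | methyl 3α-(TBS-oxy)-19-(TBDPS-oxy)-12,13,14,15,16-pentanorlabd-7-en-11-oate, H9 β | CC(C)(C)[Si](C)(C)O[C@@H]1CC[C@]2(C)[C@H](CC=C(C)[C@H]2C(=O)OC)[C@]1(C)CO[Si](c3ccccc3)(c3ccccc3)C(C)(C)C | intermediate
18 | 3α-(TBS-oxy)-19-(TBDPS-oxy)-12,13,14,15,16-pentanorlabd-7-en-11-ol | CC(C)(C)[Si](C)(C)O[C@@H]1CC[C@]2(C)[C@H](CC=C(C)[C@H]2CO)[C@]1(C)CO[Si](c3ccccc3)(c3ccccc3)C(C)(C)C | intermediate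
19 | 3α-(TBS-oxy)-19-(TBDPS-oxy)-12,13,14,15,16-pentanorlabd-7-en-11-al | CC(C)(C)[Si](C)(C)O[C@@H]1CC[C@]2(C)[C@H](CC=C(C)[C@H]2C=O)[C@]1(C)CO[Si](c3ccccc3)(c3ccccc3)C(C)(C)C | intermediate
20 | 3α-(TBS-oxy)-19-(TBDPS-oxy)-13,14,15,16-tetranorlabda-7,11-diene | CC(C)(C)[Si](C)(C)O[C@@H]1CC[C@]2(C)[C@H](CC=C(C)[C@H]2C=C)[C@]1(C)CO[Si](c3ccccc3)(c3ccccc3)C(C)(C)C | intermediate
21 | 2,2,6-trimethyl-4H-1,3-dioxin-4-one | CC1=CC(=O)OC(C)(C)O1 | starting material
22 | 2-(trimethylsilyl)ethanol | C[Si](C)(C)CCO | starting material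
23 | acetylketene | CC(=O)C=C=O | intermediate
24 | TMSE 3-oxobutanoate | CC(=O)CC(=O)OCC[Si](C)(C)C | intermediate
25 | tetramethylammonium (E)-enolate of 24 | C[N+](C)(C)C.C/C([O-])=C\C(=O)OCC[Si](C)(C)C | intermediate
26 | TMSE (E)-3-(trifluoromethylsulfonyloxy)but-2-enoate | C/C(OS(=O)(=O)C(F)(F)F)=C\C(=O)OCC[Si](C)(C)C | intermediate
27 | 12-(9-borabicyclo[3.3.1]nonan-9-yl)-3α-(TBS-oxy)-19-(TBDPS-oxy)-13,14,15,16-tetranorlabd-7-ene | CC(C)(C)[Si](C)(C)O[C@@H]1CC[C@]2(C)[C@H](CC=C(C)[C@H]2CCB3C4CCCC3CCC4)[C@]1(C)CO[Si](c5ccccc5)(c5ccccc5)C(C)(C)C | intermediate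
28 | TMSE (13E)-3α-(TBS-oxy)-19-(TBDPS-oxy)labda-7,13-dien-15-oate | CC(C)(C)[Si](C)(C)O[C@@H]1CC[C@]2(C)[C@H](CC=C(C)[C@H]2CC/C(C)=C/C(=O)OCC[Si](C)(C)C)[C@]1(C)CO[Si](c3ccccc3)(c3ccccc3)C(C)(C)C | intermediate
29 | TMSE (13E)-19-(TBDPS-oxy)-3α-hydroxylabda-7,13-dien-15-oate | O[C@@H]1CC[C@]2(C)[C@H](CC=C(C)[C@H]2CC/C(C)=C/C(=O)OCC[Si](C)(C)C)[C@]1(C)CO[Si](c3ccccc3)(c3ccccc3)C(C)(C)C | intermediate
30 | TMSE (13E)-19-(TBDPS-oxy)-3-oxolabda-7,13-dien-15-oate | O=C1CC[C@]2(C)[C@H](CC=C(C)[C@H]2CC/C(C)=C/C(=O)OCC[Si](C)(C)C)[C@]1(C)CO[Si](c3ccccc3)(c3ccccc3)C(C)(C)C | intermediate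
31 | TMSE (13E)-19-(TBDPS-oxy)-3β-hydroxylabda-7,13-dien-15-oate | O[C@H]1CC[C@]2(C)[C@H](CC=C(C)[C@H]2CC/C(C)=C/C(=O)OCC[Si](C)(C)C)[C@]1(C)CO[Si](c3ccccc3)(c3ccccc3)C(C)(C)C | intermediate
32 | TMSE (13E)-3β-acetoxy-19-(TBDPS-oxy)labda-7,13-dien-15-oate | CC(=O)O[C@H]1CC[C@]2(C)[C@H](CC=C(C)[C@H]2CC/C(C)=C/C(=O)OCC[Si](C)(C)C)[C@]1(C)CO[Si](c3ccccc3)(c3ccccc3)C(C)(C)C | intermediate
33 | (13E)-3β-acetoxy-19-hydroxylabda-7,13-dien-15-oic acid, ent series, (3S,4R,5S,9R,10S) | CC(=O)O[C@H]1CC[C@]2(C)[C@H](CC=C(C)[C@H]2CC/C(C)=C/C(=O)O)[C@]1(C)CO | target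

Total step count: 21. Longest linear sequence: 19 (steps 1–13 and 16–21; steps 14–15 build the side-chain fragment).

**Steps most likely to fail**

Step 8. The twisted, fully substituted diene terminus may add so slowly that Lewis acid-induced isomerisation or oligomerisation of the diene takes over. The choice between the two diene faces may also be poor.
- The fallback raises the dienophile to the aldehyde oxidation level and keeps the same two bonds. It sets out from 12.
- But-2-ynal F1 (from but-2-yn-1-ol and MnO2) is added to 12 with BF3·OEt2 in CH2Cl2 at −78 °C. The far more electrophilic ynal reacts there, and the lower temperature sharpens the face selection. This gives the 5,8-dien-11-al F2.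
- Pinnick oxidation (NaClO2, NaH2PO4, 2-methylbut-2-ene, t-BuOH–H2O) gives the 5,8-dien-11-oic acid F3.
- Esterification of F3 with Me3SiCHN2 rejoins the route at 14.

Step 10. The base may remove a hydrogen of the C17 methyl group, which lies syn to the ester, instead of H7. The dienolate may also be protonated back at the γ-position.
- The fallback accepts the carbonyl-directed kinetic deprotonation and repairs the alkene position afterwards. It sets out from 15.
- LiN(i-Pr)2 in THF at −78 °C followed by AcOH gives the exocyclic methyl 8(17)-en-11-oate F4, with H9 β set in the same way.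
- A hydrogen-atom-transfer alkene isomerisation then moves the 1,1-disubstituted alkene into the ring through the less hindered C7–H. The conditions are chloro[N,N'-bis(3,5-di-tert-butylsalicylidene)ethane-1,2-diaminato]cobalt (cat.) and PhSiH3 (cat.) in benzene at rt. This rejoins the route at 17.
- Any material that slips to the conjugated position is 15 itself and is recycled.

Step 19. The equatorial approach of the bulky hydride runs past the axial CH2OTBDPS group, so axial attack may compete and erode the C3 selectivity.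
- The fallback replaces steric control by intramolecular hydride delivery. It sets out from 30.
- HF·pyridine in THF removes the TBDPS group to give the 19-hydroxy-3-ketone F5.
- Evans–Saksena reduction (Me4NBH(OAc)3, MeCN–AcOH, −20 °C) binds boron to O19 and hands hydride to the α face of C3. This gives the anti 3β,19-diol F6.
- t-BuPh2SiCl and imidazole then silylate only the primary alcohol, which rejoins the route at 31.

**Further compounds**
F1 | step 8 | but-2-ynal | CC#CC=O
F2 | step 8 | 3α-(TBS-oxy)-19-(TBDPS-oxy)-12,13,14,15,16-pentanorlabda-5,8-dien-11-al | CC(C)(C)[Si](C)(C)O[C@@H]1CC[C@]2(C)C(=CCC(C)=C2C=O)[C@]1(C)CO[Si](c3ccccc3)(c3ccccc3)C(C)(C)C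
F3 | step 8 | 3α-(TBS-oxy)-19-(TBDPS-oxy)-12,13,14,15,16-pentanorlabda-5,8-dien-11-oic acid | CC(C)(C)[Si](C)(C)O[C@@H]1CC[C@]2(C)C(=CCC(C)=C2C(=O)O)[C@]1(C)CO[Si](c3ccccc3)(c3ccccc3)C(C)(C)C
F4 | step 10 | methyl 3α-(TBS-oxy)-19-(TBDPS-oxy)-12,13,14,15,16-pentanorlabd-8(17)-en-11-oate | CC(C)(C)[Si](C)(C)O[C@@H]1CC[C@]2(C)[C@H](CCC(=C)[C@H]2C(=O)OC)[C@]1(C)CO[Si](c3ccccc3)(c3ccccc3)C(C)(C)C
F5 | step 19 | TMSE (13E)-19-hydroxy-3-oxolabda-7,13-dien-15-oate | O=C1CC[C@]2(C)[C@H](CC=C(C)[C@H]2CC/C(C)=C/C(=O)OCC[Si](C)(C)C)[C@]1(C)CO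
F6 | step 19 | TMSE (13E)-3β,19-dihydroxylabda-7,13-dien-15-oate | O[C@H]1CC[C@]2(C)[C@H](CC=C(C)[C@H]2CC/C(C)=C/C(=O)OCC[Si](C)(C)C)[C@]1(C)CO
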